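The route rests on cutting the C2–C3 bond of pyranone ring C. Because C2 is a benzylic methine bound to O1 and is the sixth atom counted from C3 along C4, C4a, C8a and O1, it can be traced back to the OCH2 group of an aryl benzyl ether. A chiral dirhodium tetracarboxylate turns a ring A diazomethyl ketone into a carbenoid that inserts into one enantiotopic benzylic C–H, forming C2–C3, closing ring C and fixing the 2S centre in one operation. The precursor is a 2-diazo-1-arylethanone whose ring A carries the ring B benzyl ether at one ortho oxygen and silyl ethers on all other hydroxyls.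

Key step: step 11

Design notes:
- All three phenols are carried as TIPS ethers. On ring A the silyl ether next to the acyl group has to outlast a lithium enolate and aqueous amine and must keep its oxygen away from the carbenoid. On ring B a TIPS group does not shift to the neighbouring carbanion during metalation.
- The ring B side chain is attached through an arylmagnesium made by iodine–magnesium exchange, which fixes the site of attachment, and not by C-allylation of a phenoxide.
- The tertiary alcohol is capped as its TES ether so that no O–H bond is offered to the carbenoid.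

Assumption: the sense of induction of the dirhodium prolinate on this substrate cannot be assigned beforehand; Rh2(BSP)4 is to be used in whichever enantiomeric series favours the 2S product.

**Route**

Step 1
Reactants: 1 geranyl acetate
Product: 3 (2E)-7-hydroxy-3,7-dimethyloct-2-en-1-yl acetate, via organomercurial adduct 2 (not isolated)
Conditions: Hg(OAc)2 (1.0 equiv), THF/H2O 1:1, rt; then NaBH4, 3 M aq. NaOH, 0 °C, short contact
Reagents that add atoms: water, O
Why: Oxymercuration–demercuration; Hg(OAc)2 should add to the distal trisubstituted alkene (the 2,3-alkene is deactivated by the allylic acetoxy group) with Markovnikov delivery of water to C7, and NaBH4 then replaces mercury by hydrogen, so no stereocentre remains.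

Step 2
Reactants: 3 (2E)-7-hydroxy-3,7-dimethyloct-2-en-1-yl acetate
Product: 4 (2E)-3,7-dimethyl-7-(triethylsilyloxy)oct-2-en-1-yl acetate
Conditions: TESOTf, 2,6-lutidine, CH2Cl2, −78 to 0 °C
Reagents that add atoms: triethylsilyl trifluoromethanesulfonate, CC[Si](CC)(CC)OS(=O)(=O)C(F)(F)F
Why: Silylation of a hindered tertiary alcohol with a silyl triflate and a non-nucleophilic base, to which the allylic acetate and the alkene are inert.

Step 3
Reactants: 4 (2E)-3,7-dimethyl-7-(triethylsilyloxy)oct-2-en-1-yl acetate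
Product: 5 (2E)-3,7-dimethyl-7-(triethylsilyloxy)oct-2-en-1-ol
Conditions: K2CO3 (0.2 equiv), MeOH, rt
Reagents that add atoms: none
Why: Base-catalysed transesterification removes the acetate as methyl acetate, and a tertiary TES ether is stable to carbonate in methanol.

Step 4
Reactants: 5 (2E)-3,7-dimethyl-7-(triethylsilyloxy)oct-2-en-1-ol
Product: 6 (2E)-1-bromo-3,7-dimethyl-7-(triethylsilyloxy)oct-2-ene
Conditions: CBr4, PPh3, CH2Cl2, 0 °C; used without storage
Reagents that add atoms: carbon tetrabromide, BrC(Br)(Br)Br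
Why: Appel reaction; bromide displaces the oxyphosphonium at the primary allylic carbon under neutral conditions that spare the TES ether and keep the E geometry.

Step 5
Reactants: 7 methyl 4-hydroxy-3-iodobenzoate
Product: 8 methyl 3-iodo-4-(triisopropylsilyloxy)benzoate
Conditions: TIPSCl, imidazole, DMF, rt
Reagents that add atoms: chlorotriisopropylsilane, CC(C)[Si](Cl)(C(C)C)C(C)C
Why: Imidazole-mediated silylation of a phenol; TIPS is chosen because it resists retro-Brook migration to an adjacent aryl–metal carbon and survives the later basic steps.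

Step 6
Reactants: 8 methyl 3-iodo-4-(triisopropylsilyloxy)benzoate; 6 (2E)-1-bromo-3,7-dimethyl-7-(triethylsilyloxy)oct-2-ene
Product: 10 methyl 3-[(2E)-3,7-dimethyl-7-(triethylsilyloxy)oct-2-en-1-yl]-4-(triisopropylsilyloxy)benzoate, via arylmagnesium chloride 9 (not isolated)
Conditions: i-PrMgCl·LiCl, THF, −30 °C; then Li2CuCl4 (5 mol %), 6, −30 to 0 °C
Reagents that add atoms: none
Why: Iodine–magnesium exchange with the turbo-Grignard reagent is faster than addition to the ester at −30 °C, and the copper-catalysed coupling of an arylmagnesium with a γ,γ-disubstituted allylic bromide should go at the unhindered α-carbon (SN2) with retention of the E alkene.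

Step 7
Reactants: 10 methyl 3-[(2E)-3,7-dimethyl-7-(triethylsilyloxy)oct-2-en-1-yl]-4-(triisopropylsilyloxy)benzoate
Product: 11 {3-[(2E)-3,7-dimethyl-7-(triethylsilyloxy)oct-2-en-1-yl]-4-(triisopropylsilyloxy)phenyl}methanol
Conditions: i-Bu2AlH (2.5 equiv), CH2Cl2, −78 °C; aq. potassium sodium tartrate (KNaC4H4O6)
Reagents that add atoms: none
Why: Hydride reduction of the benzoate ester to the benzylic alcohol; silyl ethers and the isolated alkene do not react with i-Bu2AlH at low temperature.

Step 8
Reactants: 12 2,4,6-trihydroxyacetophenone (dried)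
Product: 13 1-[2-hydroxy-4,6-bis(triisopropylsilyloxy)phenyl]ethanone
Conditions: TIPSCl (2.1 equiv), imidazole, DMF, 0 °C to rt
Reagents that add atoms: chlorotriisopropylsilane, CC(C)[Si](Cl)(C(C)C)C(C)C
Why: Selective bis-silylation; the 4-OH and one ortho OH should silylate readily, whereas the last ortho hydroxyl is held in a hydrogen bond to the carbonyl group and is too hindered for the bulky silyl chloride.

Step 9
Reactants: 13 1-[2-hydroxy-4,6-bis(triisopropylsilyloxy)phenyl]ethanone; 11 {3-[(2E)-3,7-dimethyl-7-(triethylsilyloxy)oct-2-en-1-yl]-4-(triisopropylsilyloxy)phenyl}methanol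
Product: 14 1-[2-({3-[(2E)-3,7-dimethyl-7-(triethylsilyloxy)oct-2-en-1-yl]-4-(triisopropylsilyloxy)phenyl}methoxy)-4,6-bis(triisopropylsilyloxy)phenyl]ethanone
Conditions: PPh3, DIAD, THF, 0 °C to rt
Reagents that add atoms: none
Why: Mitsunobu etherification joins the acidic chelated phenol to the primary benzylic alcohol under neutral conditions, which the base-labile aryl silyl ethers tolerate.

Step 10
Reactants: 14 1-[2-({3-[(2E)-3,7-dimethyl-7-(triethylsilyloxy)oct-2-en-1-yl]-4-(triisopropylsilyloxy)phenyl}methoxy)-4,6-bis(triisopropylsilyloxy)phenyl]ethanone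
Product: 16 2-diazo-1-[2-({3-[(2E)-3,7-dimethyl-7-(triethylsilyloxy)oct-2-en-1-yl]-4-(triisopropylsilyloxy)phenyl}methoxy)-4,6-bis(triisopropylsilyloxy)phenyl]ethanone, via trifluoroacetyl diketone 15 (not isolated)
Conditions: LiN(SiMe3)2, THF, −78 °C; CF3CO2CH2CF3; aq. NH4Cl work-up; then MsN3, Et3N, H2O (1 equiv), MeCN, rt
Reagents that add atoms: methanesulfonyl azide, CS(=O)(=O)N=[N+]=[N-]
Why: Detrifluoroacetylative diazo transfer; the kinetic lithium enolate of the methyl ketone is C-trifluoroacetylated, and the activated 1,3-diketone takes the diazo group from the sulfonyl azide while the trifluoroacetyl group leaves as the N-acylsulfonamide.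

Step 11
Reactants: 16 2-diazo-1-[2-({3-[(2E)-3,7-dimethyl-7-(triethylsilyloxy)oct-2-en-1-yl]-4-(triisopropylsilyloxy)phenyl}methoxy)-4,6-bis(triisopropylsilyloxy)phenyl]ethanone
Product: 17 (2S)-2-{3-[(2E)-3,7-dimethyl-7-(triethylsilyloxy)oct-2-en-1-yl]-4-(triisopropylsilyloxy)phenyl}-5,7-bis(triisopropylsilyloxy)-2,3-dihydro-4H-chromen-4-one
Conditions: Rh2(BSP)4 (BSP = N-benzenesulfonylprolinate; 2 mol %), CH2Cl2, 0 °C to rt, slow addition of 16 at high dilution
Reagents that add atoms: none
Why: The dirhodium tetracarboxylate decomposes the diazo ketone with loss of N2 to an electrophilic rhodium carbenoid at C3, which inserts into a C–H bond of the OCH2Ar group through a concerted, asynchronous three-centre transition state with hydride-shift character, after which the catalyst is released. The closest known reaction type is the intramolecular C–H insertion of 2-alkoxyaryl diazomethyl ketones under chiral dirhodium carboxylate catalysis, which gives 2-substituted chroman-4-ones. Ring C closes by a 1,6-insertion (C3 to C2 across C4, C4a, C8a and O1); the six-membered mode is the only one open because the 1,5-position is the ether oxygen itself, and that oxygen activates the C–H bond next to it. The new centre C2 is set by the catalyst alone: the chiral prolinate ligands around the rhodium-bound carbene make the two enantiotopic benzylic hydrogens diastereotopic in the transition state, and the ligand antipode that leads to 2S is used. The step needs C–H insertion to win over oxonium ylide formation at O1 with [1,2]-benzyl shift, over attack at the second ortho oxygen and over bimolecular reaction with the side-chain alkene; the doubly activated C–H bond (ether oxygen plus electron-rich ring B), the bulky TIPS ether that shields the other ortho oxygen and has no activated C–H, the silylated tertiary alcohol and slow addition should secure this.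

Step 12
Reactants: 17 (2S)-2-{3-[(2E)-3,7-dimethyl-7-(triethylsilyloxy)oct-2-en-1-yl]-4-(triisopropylsilyloxy)phenyl}-5,7-bis(triisopropylsilyloxy)-2,3-dihydro-4H-chromen-4-one
Product: 18 (2S)-5,7-dihydroxy-2-{4-hydroxy-3-[(2E)-7-hydroxy-3,7-dimethyloct-2-en-1-yl]phenyl}-2,3-dihydro-4H-chromen-4-one
Conditions: TBAF/AcOH 1:1 (excess), THF, 0 °C to rt
Reagents that add atoms: none
Why: Fluoride-mediated cleavage of the three aryl TIPS ethers (fast) and the tertiary TES ether (slower); the acetic acid buffer keeps the phenols protonated, so the retro-oxa-Michael ring opening that would racemise C2 should not occur.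

**Compound list**

1 | geranyl acetate | C/C(=C\COC(C)=O)CCC=C(C)C | starting material
2 | organomercurial adduct (not isolated, racemic at C6): (2E)-6-(acetoxymercurio)-7-hydroxy-3,7-dimethyloct-2-en-1-yl acetate | C/C(=C\COC(C)=O)CCC([Hg]OC(C)=O)C(C)(C)O | intermediate
3 | (2E)-7-hydroxy-3,7-dimethyloct-2-en-1-yl acetate | C/C(=C\COC(C)=O)CCCC(C)(C)O | intermediate
4 | (2E)-3,7-dimethyl-7-(triethylsilyloxy)oct-2-en-1-yl acetate | C/C(=C\COC(C)=O)CCCC(C)(C)O[Si](CC)(CC)CC | intermediate
5 | (2E)-3,7-dimethyl-7-(triethylsilyloxy)oct-2-en-1-ol | C/C(=C\CO)CCCC(C)(C)O[Si](CC)(CC)CC | intermediate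
6 | (2E)-1-bromo-3,7-dimethyl-7-(triethylsilyloxy)oct-2-ene | C/C(=C\CBr)CCCC(C)(C)O[Si](CC)(CC)CC | intermediate
7 | methyl 4-hydroxy-3-iodobenzoate | COC(=O)c1ccc(O)c(I)c1 | starting material
8 | methyl 3-iodo-4-(triisopropylsilyloxy)benzoate | COC(=O)c1ccc(O[Si](C(C)C)(C(C)C)C(C)C)c(I)c1 | intermediate
9 | arylmagnesium chloride (not isolated): [5-(methoxycarbonyl)-2-(triisopropylsilyloxy)phenyl]magnesium chloride | COC(=O)c1ccc(O[Si](C(C)C)(C(C)C)C(C)C)c([Mg]Cl)c1 | intermediate
10 | methyl 3-[(2E)-3,7-dimethyl-7-(triethylsilyloxy)oct-2-en-1-yl]-4-(triisopropylsilyloxy)benzoate | C/C(=C\Cc1cc(C(=O)OC)ccc1O[Si](C(C)C)(C(C)C)C(C)C)CCCC(C)(C)O[Si](CC)(CC)CC | intermediate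
11 | {3-[(2E)-3,7-dimethyl-7-(triethylsilyloxy)oct-2-en-1-yl]-4-(triisopropylsilyloxy)phenyl}methanol | C/C(=C\Cc1cc(CO)ccc1O[Si](C(C)C)(C(C)C)C(C)C)CCCC(C)(C)O[Si](CC)(CC)CC | intermediate
12 | 2,4,6-trihydroxyacetophenone | CC(=O)c1c(O)cc(O)cc1O | starting material
13 | 1-[2-hydroxy-4,6-bis(triisopropylsilyloxy)phenyl]ethanone | CC(=O)c1c(O)cc(O[Si](C(C)C)(C(C)C)C(C)C)cc1O[Si](C(C)C)(C(C)C)C(C)C | intermediate
14 | 1-[2-({3-[(2E)-3,7-dimethyl-7-(triethylsilyloxy)oct-2-en-1-yl]-4-(triisopropylsilyloxy)phenyl}methoxy)-4,6-bis(triisopropylsilyloxy)phenyl]ethanone | C/C(=C\Cc1cc(COc2cc(O[Si](C(C)C)(C(C)C)C(C)C)cc(O[Si](C(C)C)(C(C)C)C(C)C)c2C(C)=O)ccc1O[Si](C(C)C)(C(C)C)C(C)C)CCCC(C)(C)O[Si](CC)(CC)CC | intermediate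
15 | trifluoroacetyl diketone (not isolated): 4,4,4-trifluoro-1-[aryl as in 14]butane-1,3-dione | C/C(=C\Cc1cc(COc2cc(O[Si](C(C)C)(C(C)C)C(C)C)cc(O[Si](C(C)C)(C(C)C)C(C)C)c2C(=O)CC(=O)C(F)(F)F)ccc1O[Si](C(C)C)(C(C)C)C(C)C)CCCC(C)(C)O[Si](CC)(CC)CC | intermediate
16 | 2-diazo-1-[2-({3-[(2E)-3,7-dimethyl-7-(triethylsilyloxy)oct-2-en-1-yl]-4-(triisopropylsilyloxy)phenyl}methoxy)-4,6-bis(triisopropylsilyloxy)phenyl]ethanone | C/C(=C\Cc1cc(COc2cc(O[Si](C(C)C)(C(C)C)C(C)C)cc(O[Si](C(C)C)(C(C)C)C(C)C)c2C(=O)C=[N+]=[N-])ccc1O[Si](C(C)C)(C(C)C)C(C)C)CCCC(C)(C)O[Si](CC)(CC)CC | intermediate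
17 | (2S)-2-{3-[(2E)-3,7-dimethyl-7-(triethylsilyloxy)oct-2-en-1-yl]-4-(triisopropylsilyloxy)phenyl}-5,7-bis(triisopropylsilyloxy)-2,3-dihydro-4H-chromen-4-one | C/C(=C\Cc1cc([C@@H]2CC(=O)c3c(O[Si](C(C)C)(C(C)C)C(C)C)cc(O[Si](C(C)C)(C(C)C)C(C)C)cc3O2)ccc1O[Si](C(C)C)(C(C)C)C(C)C)CCCC(C)(C)O[Si](CC)(CC)CC | intermediate
18 | (2S)-5,7-dihydroxy-2-{4-hydroxy-3-[(2E)-7-hydroxy-3,7-dimethyloct-2-en-1-yl]phenyl}-2,3-dihydro-4H-chromen-4-one | C/C(=C\Cc1cc([C@@H]2CC(=O)c3c(O)cc(O)cc3O2)ccc1O)CCCC(C)(C)O | target

**Step count and risks**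

Total step count: 12. Longest linear sequence: 10 steps (steps 1, 2, 3, 4, 6, 7, 9, 10, 11, 12).

Steps most likely to fail:

1. Step 11 (key step). The carbenoid may be diverted to an oxonium ylide at the ether oxygen followed by [1,2]-benzyl shift, or the catalyst may discriminate poorly between the two enantiotopic benzylic hydrogens. The fallback replaces carbenoid chemistry by a palladium-catalysed asymmetric conjugate addition of an arylboronic acid to a chromone; it sets out from 13 and 6 and comes back to the route at 17.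
   - Chromone: compound 13 is condensed with N,N-dimethylformamide dimethyl acetal (toluene, 90 °C) to the enaminone F1, which is closed with TsOH in CH2Cl2, with loss of dimethylamine, to 5,7-bis(triisopropylsilyloxy)chromen-4-one F2.
   - Boronic acid: commercial 4-bromo-2-iodophenol (Oc1ccc(Br)cc1I) is silylated (TIPSCl, imidazole, DMF) to the aryl silyl ether F3. Selective iodine–magnesium exchange (i-PrMgCl·LiCl, THF, −30 °C) and Li2CuCl4-catalysed allylation with bromide 6 give the aryl bromide F4. Bromine–lithium exchange (n-BuLi, THF, −78 °C), B(Oi-Pr)3 and mild aqueous hydrolysis give the arylboronic acid F5.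
   - Union: addition of F5 to F2 with Pd(OCOCF3)2, the tert-butyl pyridine-oxazoline ligand antipode that gives the 2S product, NH4PF6 and H2O in ClCH2CH2Cl at 60 °C should deliver 17, which then enters step 12.

2. Step 6. The arylmagnesium may attack the γ-carbon and give the branched isomer, the alkene geometry may erode through allylcopper isomerisation, or the arylmagnesium may add to the ester. The fallback is a Stille coupling, which sets out from 6 and 8 and comes back at 10. Bromide 6 is treated with Bu3SnLi (from Bu3SnH and LiN(i-Pr)2, THF, −78 °C) to give the allylstannane F6. Coupling of F6 with aryl iodide 8 (Pd(PPh3)4, DMF, 80 °C) transfers the allyl group at its unsubstituted terminus and should give 10 without any aryl–metal intermediate.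

3. Step 10. The ortho silyl group may transfer from the phenol oxygen to the enolate oxygen, C-acylation of the hindered enolate may be slow, or an aryl silyl ether may be lost in the aqueous amine stage. The fallback installs the diazo group by substitution and elimination instead of diazo transfer; it sets out from 14 and comes back at 16. Soft enolisation of 14 (TMSOTf, Et3N, CH2Cl2, 0 °C) gives the trimethylsilyl enol ether F7. NBS in THF at −78 °C converts it into the bromomethyl ketone F8. Treatment of F8 with N,N'-ditosylhydrazine and DBU (THF, 0 °C) displaces bromide and eliminates two sulfinate groups to give 16.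

**Further compounds**

F1 | step 11 | (2E)-3-(dimethylamino)-1-[2-hydroxy-4,6-bis(triisopropylsilyloxy)phenyl]prop-2-en-1-one | CN(C)/C=C/C(=O)c1c(O)cc(O[Si](C(C)C)(C(C)C)C(C)C)cc1O[Si](C(C)C)(C(C)C)C(C)C
F2 | step 11 | 5,7-bis(triisopropylsilyloxy)-4H-chromen-4-one | O=c1ccoc2cc(O[Si](C(C)C)(C(C)C)C(C)C)cc(O[Si](C(C)C)(C(C)C)C(C)C)c12
F3 | step 11 | (4-bromo-2-iodophenoxy)triisopropylsilane | CC(C)[Si](Oc1ccc(Br)cc1I)(C(C)C)C(C)C
F4 | step 11 | {4-bromo-2-[(2E)-3,7-dimethyl-7-(triethylsilyloxy)oct-2-en-1-yl]phenoxy}triisopropylsilane | C/C(=C\Cc1cc(Br)ccc1O[Si](C(C)C)(C(C)C)C(C)C)CCCC(C)(C)O[Si](CC)(CC)CC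
F5 | step 11 | {3-[(2E)-3,7-dimethyl-7-(triethylsilyloxy)oct-2-en-1-yl]-4-(triisopropylsilyloxy)phenyl}boronic acid | C/C(=C\Cc1cc(B(O)O)ccc1O[Si](C(C)C)(C(C)C)C(C)C)CCCC(C)(C)O[Si](CC)(CC)CC
F6 | step 6 | tributyl[(2E)-3,7-dimethyl-7-(triethylsilyloxy)oct-2-en-1-yl]stannane | C/C(=C\C[Sn](CCCC)(CCCC)CCCC)CCCC(C)(C)O[Si](CC)(CC)CC
F7 | step 10 | trimethylsilyl enol ether of 14: {1-[aryl as in 14]ethenyloxy}trimethylsilane | C/C(=C\Cc1cc(COc2cc(O[Si](C(C)C)(C(C)C)C(C)C)cc(O[Si](C(C)C)(C(C)C)C(C)C)c2C(=C)O[Si](C)(C)C)ccc1O[Si](C(C)C)(C(C)C)C(C)C)CCCC(C)(C)O[Si](CC)(CC)CC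
F8 | step 10 | 2-bromo-1-[2-({3-[(2E)-3,7-dimethyl-7-(triethylsilyloxy)oct-2-en-1-yl]-4-(triisopropylsilyloxy)phenyl}methoxy)-4,6-bis(triisopropylsilyloxy)phenyl]ethanone | C/C(=C\Cc1cc(COc2cc(O[Si](C(C)C)(C(C)C)C(C)C)cc(O[Si](C(C)C)(C(C)C)C(C)C)c2C(=O)CBr)ccc1O[Si](C(C)C)(C(C)C)C(C)C)CCCC(C)(C)O[Si](CC)(CC)CC
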